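Colleague, you want a quick number, and your hunch is that the two runs lie on nearly one curve. I agree, and I carry one quantity.

| flask | substrate | gas phase | remark | time |
|---|---|---|---|---|
| ochre | 0.074 M | 9.9 mM (held) | run made earlier |  |
| blue | 0.17 M | 9.9 mM (held) | run made earlier |  |
| flask | 0.11 M | 9.9 mM (held) |  | 4.0 min |

| ochre: time / min | ochre: target / % | blue: time / min | blue: target / % |
|---|---|---|---|
| 0.200 | 7.7 | 0.500 | 15.3 |
| 0.667 | 22.2 | 1.00 | 29.2 |
| 1.00 | 30.2 | 1.33 | 37.1 |
| 1.50 | 40.8 | 2.00 | 49.1 |
| 2.50 | 59.2 | 2.50 | 56.7 |

(standard deviation of a reading: 0.5 percentage points)

- at the start none of the gas phase is in solution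

- amount of target at 4.0 min, in percent of the substrate charged
- concentration of dissolved gas in solution at 4.0 min, in percent of saturation

The quantity is the apparent constant, a pseudo-first-order constant: the log of one over the share of the charge not yet target, divided by time. At 2.50 min the ochre run gives 0.359 min⁻¹ and the blue run 0.335 min⁻¹, a little lower, although blue has 2.30 times the ochre substrate. So I treat the two runs as one first-order curve, and I take the mean of these two readings, 0.347 min⁻¹. For the flask at 4.0 min that gives 75.0% target.

The forecast is a point above mine, at 76% target with dissolved gas at 95% of saturation, and it holds that “the reaction is close to first order in substrate”.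

The flask gives 72.5% target and 96.2% of saturation, so the forecast stands within its margins.

    gas phase ⇌ dissolved gas, rate k1*(csat - [dissolved gas]) (kL = 1.00 s⁻¹)
    substrate + dissolved gas → target (k = 0.690 M⁻¹ s⁻¹)
    substrate → side product (k = 8.80 × 10⁻⁴ s⁻¹)
    2 dissolved gas → self-condensation product (k = 1.40 M⁻¹ s⁻¹)

Read on the flask at 4.0 min, the apparent constant is 0.323 min⁻¹, lower than the 0.347 min⁻¹ I read off the two runs, and the flask also holds 10.1% side product. The target answer has moved by 5 points at a substrate charge of 0.585 M, or at a time of 3.37 min or 4.88 min, the other setting held. The same flask read at 2.5 min, the time at which I read the constant in the two runs, is reckoned by the constant at 58.0% target, and it gives 58.0%. At that time it holds 8.12% side product, with 34% of the charged substrate left.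

The earlier runs and the new flask were computed with constants of no real substance.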